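**Retrosynthetic overview**
1. Target 23 ⇐ 2-O-angeloyl 3,4-epoxy ketone 21. An acid-triggered 1,2-acyl shift opens the epoxide, giving the C3 angelate and C4–OH and freeing C2–OH; the acetonide is then removed.
2. 21 ⇐ 13. The C5 ketone is reduced temporarily so that the C2 ketone can be unmasked and reduced alone and the epoxidation can be hydroxyl-directed; C5 is then re-oxidised.
3. 13 ⇐ 10 by enolate hydroxylation at C6 (trans to the side chain) and acylation. The side-chain centres C8 and C10 come from a catalytic aldol and a 1,3-anti reduction.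
4. 10 ⇐ enal 4 ⇐ quinone monoketal 2 + acrolein. An enantioselective organocatalytic Rauhut–Currier coupling forms C1–C7 and the first stereocentre.
5. Rings: the only carbocycle comes intact from 4-methoxy-2-methylphenol by oxidative dearomatisation. The dioxolane (step 6) and oxirane (step 13) are temporary and are opened in step 15.

Locants C1–C11 in the text are those of the target: ring C1 (bears the side chain), C2, C3, C4 (bears the methyl), C5 (ketone), C6; side chain C7 (=CH2), C8, C9, C10, C11. α is the ring face of the C2, C3 and C6 oxygens; β is the face of the side chain and of C4–OH.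
Abbreviations in names: Ang = (2Z)-2-methylbut-2-enoyl (angelate = its ester); Q = (3S)-3-(AngO)-4-[(4S)-2,2,5,5-tetramethyl-1,3-dioxolan-4-yl]but-1-en-2-yl.
Assumption: where a chiral catalyst is named, the antipode that gives the drawn configuration is meant (the sense of induction in step 4 is assigned by analogy and must be confirmed experimentally; in step 2 a calibration run must settle the choice); angelic anhydride is taken as purchasable.

**Step 1**
Reactants: 1 4-methoxy-2-methylphenol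
Product: 2 4,4-dimethoxy-2-methylcyclohexa-2,5-dien-1-one
Conditions: PhI(OAc)2, MeOH, 0 °C
Reagents that add atoms: methanol, CO
Why: Oxidative dearomatisation of a para-methoxyphenol in methanol (hypervalent-iodine phenol oxidation) gives the achiral quinone monoketal, which already carries the ring carbons, the methyl group and oxygen at C2 and C5.

**Step 2**
Reactants: 2 4,4-dimethoxy-2-methylcyclohexa-2,5-dien-1-one; 3 acrolein
Product: 4 2-[(1S)-2,2-dimethoxy-4-methyl-5-oxocyclohex-3-en-1-yl]prop-2-enal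
Conditions: 2 (2 equiv), 3 (1 equiv, slow addition), N-[1-(diphenylphosphanyl)-3-methylbutan-2-yl]-N'-[3,5-bis(trifluoromethyl)phenyl]thiourea (10 mol %; the antipode that gives the S enal), 2-naphthol (20 mol %), toluene, 0 °C
Reagents that add atoms: none
Why: Proposed new method: an enantioselective intermolecular cross Rauhut–Currier coupling in which the phosphine adds to acrolein to give a phosphonium enolate (a latent C7 vinyl anion), the thiourea binds the dienone carbonyl, and Michael addition occurs at the unsubstituted enone carbon (more electrophilic and less hindered than the methyl-bearing enone) on one enantioface to set C1 (S), after which proton transfer and loss of the phosphine restore the acrolein double bond; the closest known reactions are the enantioselective intramolecular Rauhut–Currier desymmetrisation of cyclohexadienones and intermolecular cross Rauhut–Currier couplings of acrolein or vinyl ketones with activated alkenes.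

**Step 3**
Reactants: 5 3-hydroxy-3-methylbutan-2-one
Product: 6 3-methyl-2,3-bis(trimethylsilyloxy)but-1-ene
Conditions: LiN(i-Pr)2 (2.2 equiv), THF, −78 °C; Me3SiCl (2.5 equiv)
Reagents that add atoms: chlorotrimethylsilane, C[Si](C)(C)Cl
Why: Double deprotonation (hydroxyl, then the only enolisable methyl) and silylation give the silyl enol ether for a Mukaiyama aldol; no stereocentre.

**Step 4**
Reactants: 4 2-[(1S)-2,2-dimethoxy-4-methyl-5-oxocyclohex-3-en-1-yl]prop-2-enal; 6 3-methyl-2,3-bis(trimethylsilyloxy)but-1-ene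
Product: 8 (5S)-5-[(3S)-3-hydroxy-6-methyl-5-oxo-6-(trimethylsilyloxy)hept-1-en-2-yl]-4,4-dimethoxy-2-methylcyclohex-2-en-1-one, via bis-silyl aldol 7 (not isolated)
Conditions: B-butyl oxazaborolidinone from N-tosyl-(R)-tryptophan (20 mol %), EtCN, −78 °C; then citric acid, MeOH, 0 °C
Reagents that add atoms: none
Why: Catalytic asymmetric Mukaiyama aldol in which the chiral boron Lewis acid binds the α-substituted enal (far more electrophilic than the ring ketone), shields one face and directs the enol silane to the Si face to set C8 (S), the remote C1 centre not interfering; mild acid then cleaves only the secondary silyl ether.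

**Step 5**
Reactants: 8 (5S)-5-[(3S)-3-hydroxy-6-methyl-5-oxo-6-(trimethylsilyloxy)hept-1-en-2-yl]-4,4-dimethoxy-2-methylcyclohex-2-en-1-one
Product: 9 (5S)-5-[(3S,5S)-3,5-dihydroxy-6-methyl-6-(trimethylsilyloxy)hept-1-en-2-yl]-4,4-dimethoxy-2-methylcyclohex-2-en-1-one
Conditions: Me4NBH(OAc)3 (5 equiv), MeCN/AcOH (1:1), −30 °C
Reagents that add atoms: none
Why: Evans–Saksena hydroxyl-directed reduction, in which the C8 alkoxy(diacetoxy)borohydride delivers hydride intramolecularly through a chair six-membered transition state to give the 1,3-anti diol (C10 S); the ring enone has no directing hydroxyl and is untouched.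

**Step 6**
Reactants: 9 (5S)-5-[(3S,5S)-3,5-dihydroxy-6-methyl-6-(trimethylsilyloxy)hept-1-en-2-yl]-4,4-dimethoxy-2-methylcyclohex-2-en-1-one
Product: 10 (5S)-5-{(3S)-3-hydroxy-4-[(4S)-2,2,5,5-tetramethyl-1,3-dioxolan-4-yl]but-1-en-2-yl}-4,4-dimethoxy-2-methylcyclohex-2-en-1-one
Conditions: Me2C(OMe)2 (solvent), MeOH (2 equiv), PPTS (10 mol %), 35 °C
Reagents that add atoms: 2,2-dimethoxypropane, COC(C)(C)OC
Why: Acid-catalysed acetalisation under equilibrating conditions removes the tertiary silyl ether and gives the five-membered C10/C11 dioxolane in preference to the twist-boat dioxane of the anti-1,3-diol, while the dimethoxypropane medium keeps the ring dimethyl ketal intact; C8–OH stays free.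

**Step 7**
Reactants: 10 (5S)-5-{(3S)-3-hydroxy-4-[(4S)-2,2,5,5-tetramethyl-1,3-dioxolan-4-yl]but-1-en-2-yl}-4,4-dimethoxy-2-methylcyclohex-2-en-1-one; 11 (2Z)-2-methylbut-2-enoic anhydride (angelic anhydride)
Product: 13 (1R,6R)-5,5-dimethoxy-3-methyl-2-oxo-6-Q-cyclohex-3-en-1-yl angelate, via dipotassium dialkoxide 12 (not isolated)
Conditions: KN(SiMe3)2 (2.3 equiv), THF, −78 °C; 3-phenyl-2-(phenylsulfonyl)oxaziridine (1.3 equiv), −78 °C; then 11 (3 equiv), −78 → 0 °C
Reagents that add atoms: 3-phenyl-2-(phenylsulfonyl)oxaziridine, O=S(=O)(c1ccccc1)N1OC1c1ccccc1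
Why: Davis enolate hydroxylation at C6, the only enolisable position of the enone, with oxygen entering anti to the adjacent C1 side chain (C6–O α, trans); the two potassium alkoxides are then acylated by the anhydride without a nucleophilic catalyst, so the Z double bonds are kept.

**Step 8**
Reactants: 13 (1R,6R)-5,5-dimethoxy-3-methyl-2-oxo-6-Q-cyclohex-3-en-1-yl angelate
Product: 14 (1R,2R,6R)-2-hydroxy-5,5-dimethoxy-3-methyl-6-Q-cyclohex-3-en-1-yl angelate
Conditions: NaBH4, CeCl3·7H2O, MeOH, −78 °C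
Reagents that add atoms: none
Why: Luche 1,2-reduction with axial hydride attack gives the equatorial 5β-alcohol (trans to the C6 ester, cis to the side chain, as in carvone to cis-carveol); this centre is temporary but steers step 13 and removes the ketone before C2 is unmasked.

**Step 9**
Reactants: 14 (1R,2R,6R)-2-hydroxy-5,5-dimethoxy-3-methyl-6-Q-cyclohex-3-en-1-yl angelate
Product: 15 (1R,2R,6R)-2-(tert-butyldimethylsilyloxy)-5,5-dimethoxy-3-methyl-6-Q-cyclohex-3-en-1-yl angelate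
Conditions: t-BuMe2SiOSO2CF3, 2,6-lutidine, CH2Cl2, −78 °C
Reagents that add atoms: tert-butyldimethylsilyl trifluoromethanesulfonate, CC(C)(C)[Si](C)(C)OS(=O)(=O)C(F)(F)F
Why: Silyl protection of the only free hydroxyl keeps C5–OH distinct from the C2–OH made next; no stereocentre changes.

**Step 10**
Reactants: 15 (1R,2R,6R)-2-(tert-butyldimethylsilyloxy)-5,5-dimethoxy-3-methyl-6-Q-cyclohex-3-en-1-yl angelate
Product: 17 (1R,2R,5R,6S)-2-(tert-butyldimethylsilyloxy)-5-hydroxy-3-methyl-6-Q-cyclohex-3-en-1-yl angelate, via enone 16 (not isolated)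
Conditions: PPTS, acetone/H2O (10:1), 23 °C; solvent switch; NaBH4, CeCl3·7H2O, MeOH, −78 °C
Reagents that add atoms: water, O
Why: Mild acid hydrolyses the now allylic dimethyl ketal (acetonide and silyl ether survive in acetone), and the base-sensitive enone 16 is reduced at once under Luche conditions by axial hydride attack to the equatorial 2α-alcohol, trans to the C1 side chain.

**Step 11**
Reactants: 17 (1R,2R,5R,6S)-2-(tert-butyldimethylsilyloxy)-5-hydroxy-3-methyl-6-Q-cyclohex-3-en-1-yl angelate; 11 (2Z)-2-methylbut-2-enoic anhydride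
Product: 18 (1R,2R,5R,6S)-2-(tert-butyldimethylsilyloxy)-3-methyl-6-Q-cyclohex-3-ene-1,5-diyl diangelate
Conditions: LiN(SiMe3)2 (1.05 equiv), THF, −78 °C; 11 (1.5 equiv), −78 → −20 °C
Reagents that add atoms: none
Why: Alkoxide acylation with the anhydride (no nucleophilic catalyst, so no Z to E isomerisation) places on C2–O the angelate that will migrate to C3 in step 15; any ester migration between the α-oxygens gives the same product after acylation.

**Step 12**
Reactants: 18 (1R,2R,5R,6S)-2-(tert-butyldimethylsilyloxy)-3-methyl-6-Q-cyclohex-3-ene-1,5-diyl diangelate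
Product: 19 (1R,2R,5R,6S)-2-hydroxy-3-methyl-6-Q-cyclohex-3-ene-1,5-diyl diangelate
Conditions: HF·pyridine, pyridine, THF, 0 → 23 °C
Reagents that add atoms: none
Why: Buffered fluoride desilylation frees C5–OH without touching the esters or the acetonide and without the acyl migration that basic fluoride would cause.

**Step 13**
Reactants: 19 (1R,2R,5R,6S)-2-hydroxy-3-methyl-6-Q-cyclohex-3-ene-1,5-diyl diangelate
Product: 20 (1S,2S,3R,4R,5S,6R)-2-hydroxy-1-methyl-4-Q-7-oxabicyclo[4.1.0]heptane-3,5-diyl diangelate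
Conditions: VO(acac)2 (5 mol %), t-BuOOH, CH2Cl2, 0 °C
Reagents that add atoms: tert-butyl hydroperoxide, CC(C)(C)OO
Why: Hydroxyl-directed vanadium-catalysed epoxidation delivers oxygen to the C3=C4 alkene syn to the allylic 5β-OH and anti to the 2α-ester, giving the β-epoxide; the other alkenes have no free allylic hydroxyl or are conjugated esters.

**Step 14**
Reactants: 20 (1S,2S,3R,4R,5S,6R)-2-hydroxy-1-methyl-4-Q-7-oxabicyclo[4.1.0]heptane-3,5-diyl diangelate
Product: 21 (1R,3R,4S,5S,6R)-1-methyl-2-oxo-4-Q-7-oxabicyclo[4.1.0]heptane-3,5-diyl diangelate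
Conditions: Dess–Martin periodinane, NaHCO3, CH2Cl2, 0 → 23 °C
Reagents that add atoms: none
Why: Dess–Martin oxidation of the only free hydroxyl restores the C5 ketone under buffered, non-epimerising conditions.

**Step 15**
Reactants: 21 (1R,3R,4S,5S,6R)-1-methyl-2-oxo-4-Q-7-oxabicyclo[4.1.0]heptane-3,5-diyl diangelate
Product: 23 (3S,5S)-2-[(1S,2S,3S,4R,6R)-2,4-dihydroxy-4-methyl-3,6-bis(AngO)-5-oxocyclohexyl]-5,6-dihydroxy-6-methylhept-1-en-3-yl angelate, via acetonide 22 (not isolated)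
Conditions: BF3·OEt2 (1.5 equiv), CH2Cl2, −40 °C; H2O, −40 → 0 °C; then CF3CO2H/H2O/THF, 0 → 23 °C
Reagents that add atoms: water, O
Why: Neighbouring-group (acyloxonium) epoxide opening, in which the trans C2 angelate carbonyl attacks C3 from the α face (inversion at C3, trans-diaxial Fürst–Plattner opening, C4–OH left β), and water turns the dioxolanylium ion into an orthoacid that collapses kinetically to the axial C3 ester and equatorial C2–OH; aqueous acid then removes the acetonide.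

**Compound list**
1 | 4-methoxy-2-methylphenol | COc1ccc(O)c(C)c1 | starting material
2 | 4,4-dimethoxy-2-methylcyclohexa-2,5-dien-1-one | COC1(OC)C=CC(=O)C(C)=C1 | intermediate
3 | acrolein | C=CC=O | starting material
4 | 2-[(1S)-2,2-dimethoxy-4-methyl-5-oxocyclohex-3-en-1-yl]prop-2-enal | C=C([C@H]1C(OC)(OC)C=C(C)C(=O)C1)C=O | intermediate
5 | 3-hydroxy-3-methylbutan-2-one | CC(=O)C(C)(C)O | starting material
6 | 3-methyl-2,3-bis(trimethylsilyloxy)but-1-ene | C=C(O[Si](C)(C)C)C(C)(C)O[Si](C)(C)C | intermediate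
7 | (5S)-4,4-dimethoxy-2-methyl-5-[(3S)-6-methyl-5-oxo-3,6-bis(trimethylsilyloxy)hept-1-en-2-yl]cyclohex-2-en-1-one | C=C([C@H]1C(OC)(OC)C=C(C)C(=O)C1)[C@H](CC(=O)C(C)(C)O[Si](C)(C)C)O[Si](C)(C)C | intermediate (not isolated)
8 | (5S)-5-[(3S)-3-hydroxy-6-methyl-5-oxo-6-(trimethylsilyloxy)hept-1-en-2-yl]-4,4-dimethoxy-2-methylcyclohex-2-en-1-one | C=C([C@H]1C(OC)(OC)C=C(C)C(=O)C1)[C@H](CC(=O)C(C)(C)O[Si](C)(C)C)O | intermediate
9 | (5S)-5-[(3S,5S)-3,5-dihydroxy-6-methyl-6-(trimethylsilyloxy)hept-1-en-2-yl]-4,4-dimethoxy-2-methylcyclohex-2-en-1-one | C=C([C@H]1C(OC)(OC)C=C(C)C(=O)C1)[C@H](C[C@H](O)C(C)(C)O[Si](C)(C)C)O | intermediate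
10 | (5S)-5-{(3S)-3-hydroxy-4-[(4S)-2,2,5,5-tetramethyl-1,3-dioxolan-4-yl]but-1-en-2-yl}-4,4-dimethoxy-2-methylcyclohex-2-en-1-one | C=C([C@H]1C(OC)(OC)C=C(C)C(=O)C1)[C@H](C[C@@H]2OC(C)(C)OC2(C)C)O | intermediate
11 | (2Z)-2-methylbut-2-enoic anhydride (angelic anhydride) | C/C=C(/C)C(=O)OC(=O)/C(C)=C\C | starting material
12 | dipotassium dialkoxide of (5R,6R)-6-hydroxy-5-{(3S)-3-hydroxy-4-[(4S)-2,2,5,5-tetramethyl-1,3-dioxolan-4-yl]but-1-en-2-yl}-4,4-dimethoxy-2-methylcyclohex-2-en-1-one | C=C([C@H]1C(OC)(OC)C=C(C)C(=O)[C@@H]1[O-])[C@H](C[C@@H]2OC(C)(C)OC2(C)C)[O-].[K+].[K+] | intermediate (not isolated)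
13 | (1R,6R)-5,5-dimethoxy-3-methyl-2-oxo-6-Q-cyclohex-3-en-1-yl angelate | C=C([C@H]1C(OC)(OC)C=C(C)C(=O)[C@@H]1OC(=O)/C(C)=C\C)[C@H](C[C@@H]2OC(C)(C)OC2(C)C)OC(=O)/C(C)=C\C | intermediate
14 | (1R,2R,6R)-2-hydroxy-5,5-dimethoxy-3-methyl-6-Q-cyclohex-3-en-1-yl angelate | C=C([C@H]1C(OC)(OC)C=C(C)[C@@H](O)[C@@H]1OC(=O)/C(C)=C\C)[C@H](C[C@@H]2OC(C)(C)OC2(C)C)OC(=O)/C(C)=C\C | intermediate
15 | (1R,2R,6R)-2-(tert-butyldimethylsilyloxy)-5,5-dimethoxy-3-methyl-6-Q-cyclohex-3-en-1-yl angelate | C=C([C@H]1C(OC)(OC)C=C(C)[C@@H](O[Si](C)(C)C(C)(C)C)[C@@H]1OC(=O)/C(C)=C\C)[C@H](C[C@@H]2OC(C)(C)OC2(C)C)OC(=O)/C(C)=C\C | intermediate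
16 | (1R,2R,6R)-2-(tert-butyldimethylsilyloxy)-3-methyl-5-oxo-6-Q-cyclohex-3-en-1-yl angelate | C=C([C@H]1C(=O)C=C(C)[C@@H](O[Si](C)(C)C(C)(C)C)[C@@H]1OC(=O)/C(C)=C\C)[C@H](C[C@@H]2OC(C)(C)OC2(C)C)OC(=O)/C(C)=C\C | intermediate (not isolated)
17 | (1R,2R,5R,6S)-2-(tert-butyldimethylsilyloxy)-5-hydroxy-3-methyl-6-Q-cyclohex-3-en-1-yl angelate | C=C([C@H]1[C@H](O)C=C(C)[C@@H](O[Si](C)(C)C(C)(C)C)[C@@H]1OC(=O)/C(C)=C\C)[C@H](C[C@@H]2OC(C)(C)OC2(C)C)OC(=O)/C(C)=C\C | intermediate
18 | (1R,2R,5R,6S)-2-(tert-butyldimethylsilyloxy)-3-methyl-6-Q-cyclohex-3-ene-1,5-diyl diangelate | C=C([C@H]1[C@H](OC(=O)/C(C)=C\C)C=C(C)[C@@H](O[Si](C)(C)C(C)(C)C)[C@@H]1OC(=O)/C(C)=C\C)[C@H](C[C@@H]2OC(C)(C)OC2(C)C)OC(=O)/C(C)=C\C | intermediate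
19 | (1R,2R,5R,6S)-2-hydroxy-3-methyl-6-Q-cyclohex-3-ene-1,5-diyl diangelate | C=C([C@H]1[C@H](OC(=O)/C(C)=C\C)C=C(C)[C@@H](O)[C@@H]1OC(=O)/C(C)=C\C)[C@H](C[C@@H]2OC(C)(C)OC2(C)C)OC(=O)/C(C)=C\C | intermediate
20 | (1S,2S,3R,4R,5S,6R)-2-hydroxy-1-methyl-4-Q-7-oxabicyclo[4.1.0]heptane-3,5-diyl diangelate | C=C([C@H]1[C@H](OC(=O)/C(C)=C\C)[C@H]3O[C@@]3(C)[C@@H](O)[C@@H]1OC(=O)/C(C)=C\C)[C@H](C[C@@H]2OC(C)(C)OC2(C)C)OC(=O)/C(C)=C\C | intermediate
21 | (1R,3R,4S,5S,6R)-1-methyl-2-oxo-4-Q-7-oxabicyclo[4.1.0]heptane-3,5-diyl diangelate | C=C([C@H]1[C@H](OC(=O)/C(C)=C\C)[C@H]3O[C@@]3(C)C(=O)[C@@H]1OC(=O)/C(C)=C\C)[C@H](C[C@@H]2OC(C)(C)OC2(C)C)OC(=O)/C(C)=C\C | intermediate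
22 | 10,11-O-isopropylidene acetal of 23 (target locants 1S,2S,3S,4R,6R,8S,10S) | C=C([C@H]1[C@H](O)[C@H](OC(=O)/C(C)=C\C)[C@@](C)(O)C(=O)[C@@H]1OC(=O)/C(C)=C\C)[C@H](C[C@@H]2OC(C)(C)OC2(C)C)OC(=O)/C(C)=C\C | intermediate (not isolated)
23 | (3S,5S)-2-[(1S,2S,3S,4R,6R)-2,4-dihydroxy-4-methyl-3,6-bis(AngO)-5-oxocyclohexyl]-5,6-dihydroxy-6-methylhept-1-en-3-yl angelate (CNP0215698.1) | C=C([C@H]1[C@H](O)[C@H](OC(=O)/C(C)=C\C)[C@@](C)(O)C(=O)[C@@H]1OC(=O)/C(C)=C\C)[C@H](C[C@H](O)C(C)(C)O)OC(=O)/C(C)=C\C | target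

**Step count and risks**
Total steps: 15. Longest linear sequence: 14 (1 → 23 through steps 1, 2 and 4–15; step 3 is a one-step branch).

Most likely to fail, first: step 2, the proposed cross Rauhut–Currier coupling. Acrolein may self-couple or polymerise, the methyl-bearing enone may compete, and the enantioselectivity is unproven. The fallback uses known chemistry, sets out from 2 and comes back at 4. A rhodium-catalysed asymmetric conjugate alkenylation (Hayashi–Miyaura type: [RhCl(C2H4)2]2, a chiral 2,5-diphenylbicyclo[2.2.2]octa-2,5-diene ligand, aqueous KOH, dioxane) of 2 with 2-[3-(tert-butyldimethylsilyloxy)prop-1-en-2-yl]-4,4,5,5-tetramethyl-1,3,2-dioxaborolane gives (5S)-5-[3-(tert-butyldimethylsilyloxy)prop-1-en-2-yl]-4,4-dimethoxy-2-methylcyclohex-2-en-1-one F1. HF·pyridine then gives (5S)-5-(3-hydroxyprop-1-en-2-yl)-4,4-dimethoxy-2-methylcyclohex-2-en-1-one F2, and MnO2 oxidises the allylic alcohol to enal 4.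

Second: step 15, the acyl-shift epoxide opening. The orthoacid could collapse to the C2 ester, the angelate could isomerise to the tiglate in the cationic intermediate, or the deactivated epoxy ketone could resist opening. The fallback sets out from 14 and comes back at the target 23, replacing the shift by an intermolecular carboxylate opening and a hydroxyl-directed reduction. VO(acac)2/t-BuOOH on 14 (directed by the 5β-OH) gives the 3β,4β-epoxy alcohol with the ring ketal kept, (1S,2S,3R,4R,6S)-2-hydroxy-5,5-dimethoxy-1-methyl-4-Q-7-oxabicyclo[4.1.0]heptan-3-yl angelate F5. Dess–Martin oxidation gives the epoxy ketone (1R,3R,4R,6S)-5,5-dimethoxy-1-methyl-2-oxo-4-Q-7-oxabicyclo[4.1.0]heptan-3-yl angelate F6. Aqueous CF3CO2H removes both acetals to give the 3,4-epoxy-2,5-dione with free C10/C11 diol F7. Angelic acid (excess) with Cs2CO3 (0.3 equiv) in DMF opens the epoxide at C3, which is α to the new C2 ketone, with inversion, giving the 2-oxo analogue of the target F8. This compound is elimination-prone and must be kept away from base. Me4NBH(OAc)3 in MeCN/AcOH, directed by the tertiary C4–OH (1,3-anti), then gives 23.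

Third: step 7, the one-pot hydroxylation and double acylation. The enolate may add to the sulfonimine by-product, the α-keto alkoxide may epimerise or rearrange, and O-acylation of unreacted enolate is possible. The fallback sets out from 10 and comes back at 13, using an isolated silyl enol ether and electrophilic oxidation. Me3SiOSO2CF3/Et3N gives the bis-silyl compound trimethyl{[(3S)-2-[(1S)-6,6-dimethoxy-4-methyl-3-(trimethylsilyloxy)cyclohexa-2,4-dien-1-yl]-4-[(4S)-2,2,5,5-tetramethyl-1,3-dioxolan-4-yl]but-1-en-3-yl]oxy}silane F3. Rubottom oxidation with dimethyldioxirane (anti to the C1 side chain) and citric acid/MeOH work-up give the diol (5R,6R)-6-hydroxy-5-{(3S)-3-hydroxy-4-[(4S)-2,2,5,5-tetramethyl-1,3-dioxolan-4-yl]but-1-en-2-yl}-4,4-dimethoxy-2-methylcyclohex-2-en-1-one F4. This is acylated with 11 after deprotonation with LiN(SiMe3)2 at −78 °C to give 13.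

**Further compounds**
F1 | step 2 | (5S)-5-[3-(tert-butyldimethylsilyloxy)prop-1-en-2-yl]-4,4-dimethoxy-2-methylcyclohex-2-en-1-one | C=C([C@H]1C(OC)(OC)C=C(C)C(=O)C1)CO[Si](C)(C)C(C)(C)C
F2 | step 2 | (5S)-5-(3-hydroxyprop-1-en-2-yl)-4,4-dimethoxy-2-methylcyclohex-2-en-1-one | C=C([C@H]1C(OC)(OC)C=C(C)C(=O)C1)CO
F3 | step 7 | trimethyl{[(3S)-2-[(1S)-6,6-dimethoxy-4-methyl-3-(trimethylsilyloxy)cyclohexa-2,4-dien-1-yl]-4-[(4S)-2,2,5,5-tetramethyl-1,3-dioxolan-4-yl]but-1-en-3-yl]oxy}silane | C=C([C@H]1C(OC)(OC)C=C(C)C(O[Si](C)(C)C)=C1)[C@H](C[C@@H]2OC(C)(C)OC2(C)C)O[Si](C)(C)C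
F4 | step 7 | (5R,6R)-6-hydroxy-5-{(3S)-3-hydroxy-4-[(4S)-2,2,5,5-tetramethyl-1,3-dioxolan-4-yl]but-1-en-2-yl}-4,4-dimethoxy-2-methylcyclohex-2-en-1-one | C=C([C@H]1C(OC)(OC)C=C(C)C(=O)[C@@H]1O)[C@H](C[C@@H]2OC(C)(C)OC2(C)C)O
F5 | step 15 | (1S,2S,3R,4R,6S)-2-hydroxy-5,5-dimethoxy-1-methyl-4-Q-7-oxabicyclo[4.1.0]heptan-3-yl angelate | C=C([C@H]1C(OC)(OC)[C@H]3O[C@@]3(C)[C@@H](O)[C@@H]1OC(=O)/C(C)=C\C)[C@H](C[C@@H]2OC(C)(C)OC2(C)C)OC(=O)/C(C)=C\C
F6 | step 15 | (1R,3R,4R,6S)-5,5-dimethoxy-1-methyl-2-oxo-4-Q-7-oxabicyclo[4.1.0]heptan-3-yl angelate | C=C([C@H]1C(OC)(OC)[C@H]3O[C@@]3(C)C(=O)[C@@H]1OC(=O)/C(C)=C\C)[C@H](C[C@@H]2OC(C)(C)OC2(C)C)OC(=O)/C(C)=C\C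
F7 | step 15 | (1R,3R,4R,6S)-4-[(3S,5S)-3-(AngO)-5,6-dihydroxy-6-methylhept-1-en-2-yl]-1-methyl-2,5-dioxo-7-oxabicyclo[4.1.0]heptan-3-yl angelate | C=C([C@H]1C(=O)[C@H]3O[C@@]3(C)C(=O)[C@@H]1OC(=O)/C(C)=C\C)[C@H](C[C@H](O)C(C)(C)O)OC(=O)/C(C)=C\C
F8 | step 15 | 2-oxo analogue of 23 (target locants 1R,3R,4R,6R,8S,10S; C2 ketone, C3 and C6 and C8 angelates, C4 and C10 and C11 hydroxyls) | C=C([C@H]1C(=O)[C@H](OC(=O)/C(C)=C\C)[C@@](C)(O)C(=O)[C@@H]1OC(=O)/C(C)=C\C)[C@H](C[C@H](O)C(C)(C)O)OC(=O)/C(C)=C\C
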